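The spiro[5.5]undecane core is disconnected at C1–C6. In chamigrene numbering (spiro C6; ring B C1–C5; ring A C7–C11; C14 the exocyclic methylene carbon) the unit C14=C7–C6–C1–C2=C3, which runs from ring A through the spiro atom into ring B, is a 1,5-diene and therefore the output of a [3,3] shift. An anionic oxy-Cope rearrangement of an enantiopure, Birch-derived 2-vinyl-octalin-2-ol (ring-fusion C6=C7 alkene, C10 silyl ether, C11 gem-dimethyl) closes ring B, sets the quaternary stereocentre C6, unveils the C7=C14 methylene and delivers a C2=C3 enolate, trapped as its triflate. Methyl coupling, invertive C10 bromination and C2/C3 chlorobromination via an epoxide complete the target.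

Key step: step 6

Remark on the chemistry: the remote C10 silyloxy centre is assumed to exert no useful facial bias on the vinyl addition of step 5, so the two carbinol epimers should form in comparable amounts; only the (2S) epimer 9, isolated by chromatography, is carried forward. Spiro compounds carry the chamigrene locants defined above.

Step 1
Reactants: 1 6-methoxy-3,4-dihydronaphthalen-2(1H)-one (6-methoxy-2-tetralone); 2 iodomethane
Product: 3 6-methoxy-1,1-dimethyl-3,4-dihydronaphthalen-2(1H)-one
Conditions: NaH (2.2 equiv), MeI (2.5 equiv), THF, 0 °C → rt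
Reagents that add atoms: iodomethane, CI
Why: Twofold enolate C-alkylation; C1 is both benzylic and alpha to the carbonyl, so it is deprotonated and methylated twice in preference to C3, and the quaternary carbon formed cannot enolise again.

Step 2
Reactants: 3 6-methoxy-1,1-dimethyl-2-tetralone
Product: 4 (2S)-6-methoxy-1,1-dimethyl-1,2,3,4-tetrahydronaphthalen-2-ol
Conditions: (R)-Me-CBS catalyst [(3aR)-1-methyl-3,3-diphenyltetrahydro-1H,3H-pyrrolo[1,2-c][1,3,2]oxazaborole, 10 mol%], BH3·SMe2, THF, −20 °C
Reagents that add atoms: none
Why: Corey–Bakshi–Shibata reduction; the catalyst reads the quaternary C1 side as large and the C3 methylene as small, so the (R)-oxazaborolidine should deliver hydride to give the (2S)-alcohol, the future C10 oxygen in the configuration needed for later inversion.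

Step 3
Reactants: 4 (2S)-tetralol
Product: 5 tert-butyl{[(2S)-6-methoxy-1,1-dimethyl-1,2,3,4-tetrahydronaphthalen-2-yl]oxy}dimethylsilane
Conditions: TBSOTf, 2,6-lutidine, CH2Cl2, 0 °C
Reagents that add atoms: tert-butyldimethylsilyl trifluoromethanesulfonate, CC(C)(C)[Si](C)(C)OS(=O)(=O)C(F)(F)F
Why: O-silylation of a hindered neopentylic secondary alcohol with the silyl triflate; the resulting ether tolerates dissolving metal, organometallic reagents and KH, and no stereocentre is touched.

Step 4
Reactants: 5 (2S)-silyloxy methoxytetralin
Product: 7 (6S)-6-[(tert-butyldimethylsilyl)oxy]-5,5-dimethyl-3,4,5,6,7,8-hexahydronaphthalen-2(1H)-one, via dihydroanisole enol ether 6 (not isolated)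
Conditions: Li, NH3(l), THF, t-BuOH, −78 → −33 °C; then (CO2H)2, THF/MeOH/H2O, rt
Reagents that add atoms: water, O
Why: Birch reduction protonates the two unsubstituted ring positions and leaves the enol ether and the tetrasubstituted ring-fusion alkene; mild oxalic acid hydrolysis of the enol ether then stops at the non-conjugated ketone without moving the ring-fusion double bond or cleaving the silyl ether.

Step 5
Reactants: 7 (6S)-silyloxy beta,gamma-unsaturated octalone; 8 vinylmagnesium bromide
Product: 9 (2S,6S)-6-[(tert-butyldimethylsilyl)oxy]-5,5-dimethyl-2-vinyl-1,2,3,4,5,6,7,8-octahydronaphthalen-2-ol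
Conditions: CeCl3 (anhydrous, 1.5 equiv), vinylmagnesium bromide, THF, −78 °C; aq. NH4Cl; chromatographic separation of the carbinol epimers
Reagents that add atoms: vinylmagnesium bromide, C=C[Mg]Br
Why: Organocerium 1,2-addition to an easily enolised beta,gamma-unsaturated ketone, where cerium suppresses enolisation and conjugation; the carbinol centre forms without facial control, and the (2S) epimer, whose vinyl group lies anti to the silyloxy group, is isolated from its C2 epimer by chromatography.

Step 6
Reactants: 9 (2S,6S)-2-vinyl-octalin-2-ol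
Product: 12 (6S,10S)-10-[(tert-butyldimethylsilyl)oxy]-11,11-dimethyl-7-methylidenespiro[5.5]undec-2-en-3-yl trifluoromethanesulfonate, via potassium alkoxide 10 (not isolated), via potassium enolate 11 (not isolated)
Conditions: KH (1.3 equiv), 18-crown-6 (1.3 equiv), THF, 0 → 66 °C; then PhNTf2, −78 → 0 °C
Reagents that add atoms: N-phenylbis(trifluoromethanesulfonimide), O=S(=O)(N(c1ccccc1)S(=O)(=O)C(F)(F)F)C(F)(F)F
Why: KH with 18-crown-6 converts 9 into the dissociated alkoxide 10, whose 3-oxido-1,5-diene C1=C2–C3(O)–C14–C7=C6 undergoes a concerted [3,3] sigmatropic shift through a boat-shaped transition state in which the pseudoaxial vinyl group spans the cyclohexene ring from C3 to C6, so that C1–C6 forms as C3–C14 breaks and enolate 11 results, which is O-sulfonylated in the same flask. The closest known reaction type is the anionic oxy-Cope rearrangement of 1-vinylcyclohex-3-en-1-ols with trapping of the enolate as its enol triflate. Ring B (C6–C1–C2–C3–C4–C5) is closed pericyclically by bond formation between the vinyl terminus C1 and the alkene carbon C6, suprafacial on both three-carbon units, while the former carbocycle opens at C3–C14 in the same event, so a fused bicycle becomes a spirocycle. The new stereocentre C6 is governed solely by the carbinol configuration of 9: the bond can form only on the ring face that carries the vinyl group, which in the (2S) epimer is the face anti to the C10 silyloxy group, and this gives (6S). The step needs the [3,3] path to beat the 1,3-shift to C14 and alkoxide fragmentation, which the crown-ether-separated alkoxide and the enforced proximity of C1 and C6 in the boat conformer should favour, and it needs enolate 11 to be trapped without proton exchange, which excess KH, aprotic THF and triflation at −78 °C secure. Trapping at oxygen is essential, because the corresponding C3 ketone would have two equivalent arms in ring B and C6 would no longer be stereogenic.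

Step 7
Reactants: 12 spiro enol triflate; 13 methylmagnesium bromide
Product: 14 tert-butyldimethyl{[(6S,10S)-3,11,11-trimethyl-7-methylidenespiro[5.5]undec-2-en-10-yl]oxy}silane
Conditions: MeMgBr, Fe(acac)3 (5 mol%), THF/NMP, −20 → 0 °C
Reagents that add atoms: methylmagnesium bromide, C[Mg]Br
Why: Iron-catalysed Kumada-type cross-coupling of an alkenyl triflate with a methyl Grignard reagent, which replaces the triflate by the C3 methyl group without moving the C2=C3 double bond and leaves the silyl ether and the hindered exocyclic alkene untouched.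

Step 8
Reactants: 14 silyl-protected diene
Product: 15 (6S,10S)-3,11,11-trimethyl-7-methylidenespiro[5.5]undec-2-en-10-ol
Conditions: Bu4NF, THF, 50 °C
Reagents that add atoms: none
Why: Fluoride-mediated desilylation driven by Si–F bond formation; the basic medium spares the acid-sensitive exocyclic alkene and no stereocentre is affected.

Step 9
Reactants: 15 (10S)-dienol
Product: 16 (6S,10R)-10-bromo-3,11,11-trimethyl-7-methylidenespiro[5.5]undec-2-ene
Conditions: CBr4, PPh3, toluene, 60 °C
Reagents that add atoms: tetrabromomethane, BrC(Br)(Br)Br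
Why: Appel bromination; the phosphorus-activated oxygen is displaced from the rear by bromide, so C10 is inverted from S to R, and a non-polar solvent with gentle heating is chosen to favour direct displacement over ionisation at this neopentylic carbon.

Step 10
Reactants: 16 (10R)-bromo diene
Product: 17 (2S,3R,6S,10R)-10-bromo-2,3-epoxy-3,11,11-trimethyl-7-methylidenespiro[5.5]undecane
Conditions: mCPBA (1.0 equiv), NaHCO3, CH2Cl2, −20 → 0 °C
Reagents that add atoms: 3-chloroperoxybenzoic acid, O=C(OO)c1cccc(Cl)c1
Why: Prilezhaev epoxidation; the trisubstituted C2=C3 alkene is far more nucleophilic than the hindered 1,1-disubstituted C7=C14 alkene, and the peracid should approach ring B anti to C7, which is expected to sit pseudoaxial on ring B at C6 while the bulkier C11 stays pseudoequatorial, so C2 and C3 are set on the face opposite C7.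

Step 11
Reactants: 17 2,3-epoxide
Product: 18 (2R,3R,6S,10R)-10-bromo-2-chloro-3,11,11-trimethyl-7-methylidenespiro[5.5]undecan-3-ol
Conditions: LiCl, AcOH, THF, 25–40 °C
Reagents that add atoms: lithium chloride, [Li+].[Cl-]
Why: Weak-acid-assisted SN2 epoxide opening by chloride under the Fürst–Plattner rule; with C7 axial on ring B, only attack at C2 anti to the oxygen leads directly to a chair with Cl and OH trans-diaxial, and C2 is also the less substituted carbon, so C2 is inverted to (2R) while C3 keeps its oxygen.

Step 12
Reactants: 18 chlorohydrin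
Product: 19 (2R,3R,6S,10R)-3,10-dibromo-2-chloro-3,11,11-trimethyl-7-methylidenespiro[5.5]undecane (target)
Conditions: TMSBr, CH2Cl2, −30 → 0 °C
Reagents that add atoms: bromotrimethylsilane, C[Si](C)(C)Br
Why: SN1-type replacement of a tertiary hydroxyl by bromide with bromotrimethylsilane; the antiperiplanar axial C2–Cl bond should bridge the developing C3 cation from the C7 face, so bromide enters at the tertiary carbon on the face the oxygen left and C3 keeps its configuration (3R), giving the trans-diaxial bromochloride, while the low temperature limits addition of transient HBr to the C7=C14 alkene.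

Compound list
1 | 6-methoxy-3,4-dihydronaphthalen-2(1H)-one | O=C1CCc2cc(OC)ccc2C1 | starting material
2 | iodomethane | CI | starting material
3 | 6-methoxy-1,1-dimethyl-3,4-dihydronaphthalen-2(1H)-one | COc1ccc2c(c1)CCC(=O)C2(C)C | intermediate
4 | (2S)-6-methoxy-1,1-dimethyl-1,2,3,4-tetrahydronaphthalen-2-ol | COc1ccc2c(c1)CC[C@H](O)C2(C)C | intermediate
5 | tert-butyl{[(2S)-6-methoxy-1,1-dimethyl-1,2,3,4-tetrahydronaphthalen-2-yl]oxy}dimethylsilane | COc1ccc2c(c1)CC[C@H](O[Si](C)(C)C(C)(C)C)C2(C)C | intermediate
6 | tert-butyl{[(2S)-6-methoxy-1,1-dimethyl-1,2,3,4,5,8-hexahydronaphthalen-2-yl]oxy}dimethylsilane | COC1=CCC2=C(C1)CC[C@H](O[Si](C)(C)C(C)(C)C)C2(C)C | intermediate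
7 | (6S)-6-[(tert-butyldimethylsilyl)oxy]-5,5-dimethyl-3,4,5,6,7,8-hexahydronaphthalen-2(1H)-one | O=C1CCC2=C(C1)CC[C@H](O[Si](C)(C)C(C)(C)C)C2(C)C | intermediate
8 | vinylmagnesium bromide | C=C[Mg]Br | starting material
9 | (2S,6S)-6-[(tert-butyldimethylsilyl)oxy]-5,5-dimethyl-2-vinyl-1,2,3,4,5,6,7,8-octahydronaphthalen-2-ol | C=C[C@]1(O)CCC2=C(C1)CC[C@H](O[Si](C)(C)C(C)(C)C)C2(C)C | intermediate
10 | potassium (2S,6S)-6-[(tert-butyldimethylsilyl)oxy]-5,5-dimethyl-2-vinyl-1,2,3,4,5,6,7,8-octahydronaphthalen-2-olate | C=C[C@]1([O-])CCC2=C(C1)CC[C@H](O[Si](C)(C)C(C)(C)C)C2(C)C.[K+] | intermediate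
11 | potassium (6S,10S)-10-[(tert-butyldimethylsilyl)oxy]-11,11-dimethyl-7-methylidenespiro[5.5]undec-2-en-3-olate | C=C1CC[C@H](O[Si](C)(C)C(C)(C)C)C(C)(C)[C@]12CCC([O-])=CC2.[K+] | intermediate
12 | (6S,10S)-10-[(tert-butyldimethylsilyl)oxy]-11,11-dimethyl-7-methylidenespiro[5.5]undec-2-en-3-yl trifluoromethanesulfonate | C=C1CC[C@H](O[Si](C)(C)C(C)(C)C)C(C)(C)[C@]12CCC(OS(=O)(=O)C(F)(F)F)=CC2 | intermediate
13 | methylmagnesium bromide | C[Mg]Br | starting material
14 | tert-butyldimethyl{[(6S,10S)-3,11,11-trimethyl-7-methylidenespiro[5.5]undec-2-en-10-yl]oxy}silane | C=C1CC[C@H](O[Si](C)(C)C(C)(C)C)C(C)(C)[C@]12CCC(C)=CC2 | intermediate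
15 | (6S,10S)-3,11,11-trimethyl-7-methylidenespiro[5.5]undec-2-en-10-ol | C=C1CC[C@H](O)C(C)(C)[C@]12CCC(C)=CC2 | intermediate
16 | (6S,10R)-10-bromo-3,11,11-trimethyl-7-methylidenespiro[5.5]undec-2-ene | C=C1CC[C@@H](Br)C(C)(C)[C@]12CCC(C)=CC2 | intermediate
17 | (2S,3R,6S,10R)-10-bromo-2,3-epoxy-3,11,11-trimethyl-7-methylidenespiro[5.5]undecane | C=C1CC[C@@H](Br)C(C)(C)[C@]12CC[C@@]3(C)O[C@H]3C2 | intermediate
18 | (2R,3R,6S,10R)-10-bromo-2-chloro-3,11,11-trimethyl-7-methylidenespiro[5.5]undecan-3-ol | C=C1CC[C@@H](Br)C(C)(C)[C@]12CC[C@@](C)(O)[C@H](Cl)C2 | intermediate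
19 | (2R,3R,6S,10R)-3,10-dibromo-2-chloro-3,11,11-trimethyl-7-methylidenespiro[5.5]undecane | C=C1CC[C@@H](Br)C(C)(C)[C@]12CC[C@@](C)(Br)[C@H](Cl)C2 | target

Total step count: 12. Longest linear sequence: 12 steps (1 → 19).

Steps most likely to fail

Step 6 (key step). Bond formation at the fully substituted C6, next to the quaternary C11, may be slow. The 1,3-shift to the less hindered C14 terminus (two-carbon ring expansion), or heterolytic cleavage of C3–C14 followed by unselective recombination, could then overtake the concerted shift. Proton transfer to the enolate before triflation would also scramble the C2=C3 position and with it C6. The fallback keeps the disconnection but runs the shift in neutral form. Starting from 9, the tertiary hydroxyl is silylated with N-(trimethylsilyl)imidazole to give (2S,6S)-6-[(tert-butyldimethylsilyl)oxy]-5,5-dimethyl-2-[(trimethylsilyl)oxy]-2-vinyl-1,2,3,4,5,6,7,8-octahydronaphthalene F1. Thermolysis of this ether (degassed decalin in a base-washed sealed tube at about 250–300 °C, or flash vacuum thermolysis) should effect the siloxy-Cope rearrangement to the spiro trimethylsilyl enol ether F2, in which the C2=C3 position is again fixed by the shift. MeLi in THF at 0 °C then cleaves the O–Si bond to the regiodefined lithium enolate F3, which is triflated with PhNTf2 at −78 °C and rejoins the route at 12.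

Step 9. Backside attack at the neopentylic C10 is slow, so E2 loss of a C9 proton or ionisation with 1,2-methyl shift from C11 may outcompete displacement. The fallback separates activation from displacement. Starting from 15, ClCH2SO2Cl and pyridine in CH2Cl2 at 0 °C give the isolable (6S,10S)-3,11,11-trimethyl-7-methylidenespiro[5.5]undec-2-en-10-yl chloromethanesulfonate F4, which carries a far better nucleofuge than the oxyphosphonium intermediate of the one-pot reaction. Salt-free displacement with Bu4NBr in toluene at 60–80 °C should then invert C10 and rejoin the route at 16.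

Step 12. Ionisation at C3 is retarded by the neighbouring chlorine. The HBr released on silylation of the hydroxyl may therefore protonate or isomerise the C7=C14 alkene before substitution occurs, and a free C3 cation may lose a proton or be captured without facial control. The fallback gives up protic ionisation and activates the oxygen covalently under neutral conditions. Starting from 18, treatment with 1-bromo-N,N,2-trimethylprop-1-en-1-amine in CH2Cl2 at 0 → 25 °C (the alpha-haloenamine method for deoxyhalogenation of alcohols) should add the hydroxyl to the keteniminium form of the reagent and give the alkoxyiminium bromide N-[1-{[(2R,3R,6S,10R)-10-bromo-2-chloro-3,11,11-trimethyl-7-methylidenespiro[5.5]undecan-3-yl]oxy}-2-methylpropylidene]-N-methylmethanaminium bromide F5. Collapse of this ion pair, with the same chlorine bridging and bromide return at C3 on the face of the departing oxygen, expels a neutral amide and no free HBr, and arrives at 19.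

Further compounds
F1 | step 6 | (2S,6S)-6-[(tert-butyldimethylsilyl)oxy]-5,5-dimethyl-2-[(trimethylsilyl)oxy]-2-vinyl-1,2,3,4,5,6,7,8-octahydronaphthalene | C=C[C@]1(O[Si](C)(C)C)CCC2=C(C1)CC[C@H](O[Si](C)(C)C(C)(C)C)C2(C)C
F2 | step 6 | tert-butyldimethyl{[(6S,10S)-11,11-dimethyl-7-methylidene-3-[(trimethylsilyl)oxy]spiro[5.5]undec-2-en-10-yl]oxy}silane | C=C1CC[C@H](O[Si](C)(C)C(C)(C)C)C(C)(C)[C@]12CCC(O[Si](C)(C)C)=CC2
F3 | step 6 | lithium (6S,10S)-10-[(tert-butyldimethylsilyl)oxy]-11,11-dimethyl-7-methylidenespiro[5.5]undec-2-en-3-olate | C=C1CC[C@H](O[Si](C)(C)C(C)(C)C)C(C)(C)[C@]12CCC([O-])=CC2.[Li+]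
F4 | step 9 | (6S,10S)-3,11,11-trimethyl-7-methylidenespiro[5.5]undec-2-en-10-yl chloromethanesulfonate | C=C1CC[C@H](OS(=O)(=O)CCl)C(C)(C)[C@]12CCC(C)=CC2
F5 | step 12 | N-[1-{[(2R,3R,6S,10R)-10-bromo-2-chloro-3,11,11-trimethyl-7-methylidenespiro[5.5]undecan-3-yl]oxy}-2-methylpropylidene]-N-methylmethanaminium bromide | C=C1CC[C@@H](Br)C(C)(C)[C@]12CC[C@@](C)(OC(C(C)C)=[N+](C)C)[C@H](Cl)C2.[Br-]
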